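## The problem

- The skeleton is simple: a (2S)-7-hydroxyflavanone whose C8 carries the chain C1'=C2'–C3'(OH)(CH3)–C4'H2–OAc. Almost all of the difficulty sits in that chain.
- The C1'=C2' bond is Z, conjugated with ring A and flanked by O7–H and O1. It is the less stable geometry, and nothing in an open-chain precursor favours it.
- C3' is a tertiary carbinol stereocenter (R) bearing methyl, alkenyl and acetoxymethyl groups. It lies eight bonds from C2 (S), so neither center can control the other and each needs its own source of chirality.
- C8 must be substituted in preference to C6, which is also ortho to O7.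
- Three functions rule out rough treatment:
  - C2 epimerizes through retro-oxa-Michael opening to the chalcone under base.
  - The Z-styryl tertiary allylic alcohol ortho to a free phenol ionizes under acid and closes to a 2H-chromene.
  - The primary acetate does not tolerate hydroxide or alkoxide.
- The feature that opens the problem is that the two hydroxyls the target carries free, the phenolic O7–H on ring A and the tertiary O–H on C3', are 1,6-related through C7–C8–C1'=C2'–C3'. One silicon atom between these two oxygens gives an eight-membered ring (O7, C7, C8, C1', C2', C3', O, Si). That ring can hold the C1'=C2' bond only as the Z isomer.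

## Retrosynthesis

**12 ⇒ 11 (two Si–O bonds).** The target 12 is read as the cyclic silaketal 11 minus one silicon atom. In 11 the O7 and C3' oxygens are bridged by Si(iPr)2 in an eight-membered 1,3-dioxa-2-silacyclooct-6-ene fused to ring A. This replaces a geometry problem by a ring. The forward step only has to cleave two Si–O bonds with buffered fluoride, leaving the acetate, C2 and the allylic alcohol alone.

**11 ⇒ 10 (the C1'=C2' double bond).** Cutting the olefin inside the ring by a metathesis transform gives diene 10, in which both olefins are terminal vinyl groups. Against the neighbouring cut at C8–C1' (aryl–alkyne or aryl–alkenyl coupling), this cut makes the Z geometry a consequence of ring size and not of a kinetically controlled reduction or a configurationally labile organometallic. The forward reaction must close an eight-membered ring at a vinyl group on a fully substituted carbon.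

**10 ⇒ 8 + 4 (the two Si–O bonds of the tether).** Diene 10 falls into two halves of similar size, each with one stereocenter: phenol 8, (S)-7-hydroxy-8-vinylflavanone, and tertiary alcohol 4, (R)-2-hydroxy-2-methylbut-3-enyl acetate. The route is therefore convergent, and the two remote stereocenters are made independently. The forward step is a sequential double silylation with iPr2Si(OTf)2, hindered alcohol first and phenol second.

**4 ⇒ 3 ⇒ rac-1 (C3'–O bond).** Alcohol 4 is the primary monoacetate of diol 3. Diol 3 is disconnected at the tertiary C–O bond to racemic isoprene monoepoxide 1. The forward reaction is a palladium-catalysed dynamic kinetic asymmetric allylic substitution with hydrogencarbonate. Both enantiomers of 1 pass through interconverting π-allyl complexes and converge on one configuration of the tertiary carbinol. The stereocenter that is hardest to make classically therefore comes in one step from a racemic commodity epoxide.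

**8 ⇒ 7 ⇒ 6 ⇒ 5 (C8–C1', C2–phenyl, C8–I).**
- The vinyl group of 8 comes from iodide 7 by Stille coupling, which is neutral and cannot epimerize C2.
- The C2–phenyl bond of 7 comes from conjugate addition of phenylboronic acid to 7-hydroxy-8-iodochromone 6 under a chiral cationic palladium catalyst. This creates C2 without base, so the flavanone never passes through a chalcone.
- Iodide 6 comes from commercial 7-hydroxychromone 5. The pyrone ring directs electrophiles to C8, which settles the C8/C6 question at the first step.

## Roads not taken

**Alternative 1: aryl–alkyne coupling and semihydrogenation (the obvious route).**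
- Cut: C8–C1', as an sp2–sp bond.
- Forward: Sonogashira coupling of iodide 7 with (R)-2-hydroxy-2-methylbut-3-ynyl acetate A1 to give alkyne A2, then Lindlar semihydrogenation to 12.
- Why not chosen:
  - A free hydroxyl ortho to an arylalkyne adds across the triple bond under palladium/copper/amine conditions. O7 would therefore need a protecting group that is put on and taken off.
  - The amine base is a risk to C2.
  - The Z geometry would rest on stopping a hydrogenation of a hindered propargylic tertiary alcohol at the right moment. In 11 it is structural.

**Alternative 2: the target as the hydrate of a chromene.**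
- Cut: the C3'–OH bond, with O7 attached to C3' in the precursor.
- Forward: 7-O-propargyl ether A3 undergoes the thermal propargyl Claisen / 1,5-hydrogen shift / 6π-electrocyclization cascade to the angular pyranoflavanone A4. Photochemical ring opening gives ortho-quinone methide A5, and water adds 1,6 to give 12.
- Why not chosen:
  - The route is short and looks biogenetic, but A5 is planar at C3', so the carbinol configuration would be uncontrolled.
  - Electrocyclic reclosure of A5 to A4 is intramolecular and outruns hydration.
  - The geometry of the new double bond depends on the conformer that is trapped.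
  - The Claisen temperature endangers C2.

**Alternative 3: ring C closed last.**
- Cut: O1–C2.
- Forward: chalcone A6, carrying the finished side chain, is closed by an enantioselective intramolecular oxa-Michael addition.
- Why not chosen:
  - 2'-Hydroxychalcones without an extra activating group cyclize with unreliable enantioselectivity.
  - Making A6 by Claisen–Schmidt condensation requires strong base in the presence of the acetate.
  - The acid or base used for ring closure threatens the Z-allylic alcohol.
  - The most valuable intermediate would be exposed to the least certain stereochemical step.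

Key step: step 7

Assumption: in step 1 the (S,S)-diphosphine is taken to give the (R)-diol, and in step 4 the (R)-pyridinooxazoline is taken to give the (2S)-flavanone; if either sense proves opposite, the mirror-image ligand is used and nothing else changes.

## Steps

**Step 1**
Reactants: 1 racemic 2-methyl-2-vinyloxirane (isoprene monoepoxide)
Product: 3 (R)-2-methylbut-3-ene-1,2-diol, via hydrogencarbonate monoester 2 (not isolated)
Conditions: Pd2(dba)3·CHCl3 (1 mol%), (S,S)-1,2-bis[2-(diphenylphosphino)benzamido]cyclohexane (3 mol%), BEt3 (1 mol%), NaHCO3, CH2Cl2/H2O, rt
Reagents that add atoms: sodium hydrogencarbonate, [Na+].OC([O-])=O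
Why: Tsuji–Trost-type dynamic kinetic asymmetric transformation: zerovalent palladium ionizes both enantiomers of 1 to π-allyl complexes that interconvert by π–σ–π faster than they are attacked, and the boron-bound hydrogencarbonate is delivered to the substituted terminus inside the chiral pocket, so the racemate converges on the (R)-carbinol; the monoester 2 loses CO2 to give 3.

**Step 2**
Reactants: 3 (R)-2-methylbut-3-ene-1,2-diol
Product: 4 (R)-2-hydroxy-2-methylbut-3-enyl acetate
Conditions: Ac2O (1.05 equiv), pyridine, CH2Cl2, 0 °C
Reagents that add atoms: acetic anhydride, CC(=O)OC(C)=O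
Why: Selective O-acylation of the primary hydroxyl; the tertiary hydroxyl does not react without an acyl-transfer catalyst, and the stereocenter is not involved.

**Step 3**
Reactants: 5 7-hydroxychromone (7-hydroxy-4H-chromen-4-one)
Product: 6 7-hydroxy-8-iodochromone
Conditions: N-iodosuccinimide (1.05 equiv), CF3CO2H (10 mol%), MeCN, 0 °C to rt
Reagents that add atoms: N-iodosuccinimide, O=C1CCC(=O)N1I
Why: Electrophilic aromatic iodination ortho to the phenol; in 7-hydroxychromones the fused pyrone fixes the higher double-bond character in the C7–C8 bond, so electrophiles enter at C8 and not at C6, and C3 of the pyrone is much less nucleophilic than the phenol ring.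

**Step 4**
Reactants: 6 7-hydroxy-8-iodochromone
Product: 7 (2S)-7-hydroxy-8-iodoflavanone
Conditions: PhB(OH)2 (2 equiv), Pd(OCOCF3)2 (5 mol%), (R)-t-BuPyOx (6 mol%), NH4PF6 (30 mol%), H2O (5 equiv), ClCH2CH2Cl, 60 °C
Reagents that add atoms: phenylboronic acid, OB(O)c1ccccc1
Why: Catalytic asymmetric conjugate addition: the cationic divalent palladium–pyridinooxazoline complex takes up phenyl by transmetalation, inserts the C2=C3 bond of the chromone on the face left open by the tert-butyl group (this sets C2), and the palladium enolate is protonated by water; no base is present, so the flavanone cannot open to the chalcone, and the catalyst stays divalent, so the C8–I bond is not touched.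

**Step 5**
Reactants: 7 (2S)-7-hydroxy-8-iodoflavanone
Product: 8 (2S)-7-hydroxy-8-vinylflavanone
Conditions: Bu3SnCH=CH2 (1.3 equiv), Pd(PPh3)4 (5 mol%), BHT (trace), toluene, 90 °C
Reagents that add atoms: tributyl(vinyl)stannane, CCCC[Sn](CCCC)(CCCC)C=C
Why: Stille coupling (oxidative addition of zerovalent palladium into C8–I, transmetalation, reductive elimination) runs without base and tolerates the free phenol, so C2 keeps its configuration.

**Step 6**
Reactants: 4 (R)-2-hydroxy-2-methylbut-3-enyl acetate (1.2 equiv); 8 (2S)-7-hydroxy-8-vinylflavanone
Product: 10 mixed diisopropylsilaketal diene (O7 of the flavanone and the tertiary oxygen of the butenyl acetate joined through Si(iPr)2), via silyl triflate 9 (not isolated)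
Conditions: iPr2Si(OTf)2 (1.2 equiv), 2,6-lutidine (3 equiv), CH2Cl2, −78 to 0 °C; then 8, 0 °C to rt
Reagents that add atoms: diisopropylsilyl bis(trifluoromethanesulfonate), CC(C)[Si](OS(=O)(=O)C(F)(F)F)(OS(=O)(=O)C(F)(F)F)C(C)C
Why: Sequential silylation for unsymmetrical bis(alkoxy)silanes: the hindered tertiary alcohol displaces only one triflate at low temperature, and the more reactive phenol then displaces the second; 2,6-lutidine is too weak and too hindered to open the flavanone, and no stereocenter is touched.

**Step 7**
Reactants: 10 mixed diisopropylsilaketal diene
Product: 11 cyclic silaketal (eight-membered 1,3-dioxa-2-silacyclooct-6-ene fused to ring A at C7–C8, Z-configured C1'=C2', 2S and 3'R)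
Conditions: second-generation Hoveyda–Grubbs catalyst RuCl2(H2IMes)(=CH-C6H4-2-OiPr) (5–10 mol%), toluene (0.002 M), 80 °C, argon sparge
Reagents that add atoms: none
Why: The ruthenium alkylidene loads at the unhindered C8 vinyl group (giving an ortho-oxygenated benzylidene of the chelated kind that this catalyst class uses as its resting state), adds [2+2] to the tethered vinyl group on C3' and cycloreverts with loss of ethylene. The closest known reaction type is temporary-silicon-tethered ring-closing metathesis of bis(alkoxy)silanes to seven- and eight-membered silaketals, and both olefin classes used here (ortho-oxygenated styrene, vinyl group on a fully substituted carbinol carbon) are the ones that close 2,2-disubstituted 2H-chromenes by the same reaction. The ring closed is the eight-membered 1,3-dioxa-2-silacyclooct-6-ene fused to ring A across C7–C8, and it is closed by olefin metathesis at the endocyclic C1'=C2' bond. No stereocenter is made, and C2 and C3' are untouched because the medium is neutral. The selectivity needed is Z over E, and the ring secures it, since an E olefin cannot span a benzo-fused eight-membered ring. Cyclization over oligomerization is secured by high dilution, by the gem-dialkyl effect of the fully substituted C3' and the Si(iPr)2 unit, and by the fixed cis geometry of the C7–C8 aryl bond. Removal of ethylene drives the reaction, and neither olefin has an allylic hydrogen through which it could isomerize.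

**Step 8**
Reactants: 11 cyclic silaketal
Product: 12 (2S)-7-hydroxy-8-[(1Z,3R)-4-acetoxy-3-hydroxy-3-methylbut-1-enyl]flavanone (CNP0372308.1)
Conditions: Bu4NF (3 equiv), AcOH (3 equiv), THF, 0 °C to rt
Reagents that add atoms: none
Why: Fluoride-induced desilylation: the aryloxide leaves silicon first, and the remaining fluorosilyl ether of the tertiary alcohol is cleaved by a second fluoride; acetic acid keeps the medium near neutral, so the acetate neither migrates nor is lost, C2 does not epimerize, and the allylic alcohol is not ionized toward the chromene.

## Compound list

1 | racemic 2-methyl-2-vinyloxirane (isoprene monoepoxide) | CC1(C=C)CO1 | starting material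
2 | (2R)-1-hydroxy-2-methylbut-3-en-2-yl hydrogen carbonate (present as its sodium salt) | OC[C@](C)(OC(O)=O)C=C | intermediate
3 | (R)-2-methylbut-3-ene-1,2-diol | OC[C@](C)(O)C=C | intermediate
4 | (R)-2-hydroxy-2-methylbut-3-enyl acetate | CC(=O)OC[C@](C)(O)C=C | intermediate
5 | 7-hydroxychromone | O=c1ccoc2cc(O)ccc12 | starting material
6 | 7-hydroxy-8-iodochromone | O=c1ccoc2c(I)c(O)ccc12 | intermediate
7 | (2S)-7-hydroxy-8-iodoflavanone | Oc1ccc2c(c1I)O[C@H](c1ccccc1)CC2=O | intermediate
8 | (2S)-7-hydroxy-8-vinylflavanone | Oc1ccc2c(c1C=C)O[C@H](c1ccccc1)CC2=O | intermediate
9 | (2R)-2-{[diisopropyl(trifluoromethanesulfonyloxy)silyl]oxy}-2-methylbut-3-enyl acetate | CC(=O)OC[C@](C)(O[Si](C(C)C)(C(C)C)OS(=O)(=O)C(F)(F)F)C=C | intermediate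
10 | (2R)-2-({diisopropyl[((2S)-4-oxo-2-phenyl-8-vinylchroman-7-yl)oxy]silyl}oxy)-2-methylbut-3-enyl acetate | CC(=O)OC[C@](C)(O[Si](C(C)C)(C(C)C)Oc1ccc2c(c1C=C)O[C@H](c1ccccc1)CC2=O)C=C | intermediate
11 | cyclic diisopropylsilaketal of 12 (O7 and the C3' oxygen bridged by Si(iPr)2; eight-membered ring; Z olefin; 2S, 3'R) | CC(=O)OC[C@@]1(C)/C=C\c2c(ccc3c2O[C@H](c2ccccc2)CC3=O)O[Si](C(C)C)(C(C)C)O1 | intermediate
12 | (2S)-7-hydroxy-8-[(1Z,3R)-4-acetoxy-3-hydroxy-3-methylbut-1-enyl]flavanone | CC(=O)OC[C@](C)(O)/C=C\c1c(O)ccc2c1O[C@H](c1ccccc1)CC2=O | target

## Step count and risk

Total: 8 steps. Longest linear sequence: 6 steps (5 → 6 → 7 → 8 → 10 → 11 → 12, steps 3 to 8). The alcohol branch (steps 1 and 2) joins at step 6.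

**Step 7 (key step).**
- Risk: the second metathesis event at the vinyl group on the fully substituted C3' may be too slow. The benzylidene would then be consumed by intermolecular homodimerization of the styrene ends, or the catalyst would decay at the dilution required.
- Fallback: it sets out from 4 and 7 and returns at 12. The Z geometry is locked in a five-membered ring on the small fragment, where ring closure at the hindered vinyl group is far easier.
  - Alcohol 4 is transesterified with dibutyl vinylboronate (CH2Cl2, rt) to the mixed ester butyl (2R)-1-acetoxy-2-methylbut-3-en-2-yl vinylboronate F1.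
  - Second-generation Grubbs catalyst (CH2Cl2, 40 °C) closes F1 to the cyclic alkenylboronate [(5R)-2-butoxy-5-methyl-2,5-dihydro-1,2-oxaborol-5-yl]methyl acetate F2.
  - Suzuki–Miyaura coupling of F2 with iodide 7 (Pd(PPh3)4, K3PO4, THF/H2O, rt to 40 °C) gives 12 directly with retention of the olefin geometry.
  - Steps 5, 6 and 8 are then not needed. The price is a mildly basic aqueous coupling on the flavanone.

**Step 4.**
- Risk: insufficient facial selectivity on this electron-rich, 8-iodinated acceptor, erosion of enantiopurity by reversible ring opening of the product in the warm protic medium, or slow turnover because the acidic phenol binds the cationic catalyst.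
- Fallback: it sets out from 6 and returns at 7. Enantioselective catalysis is replaced by resolution.
  - The same phenyl transfer is run with the more active achiral catalyst Pd(OCOCF3)2/2,2'-bipyridine to give rac-7-hydroxy-8-iodoflavanone F3.
  - F3 is resolved kinetically by asymmetric transfer hydrogenation (RuCl(p-cymene)(TsDPEN) of the antipode that reduces the 2R ketone faster, HCO2H/Et3N). The 2R enantiomer is converted into (2R,4R)-7-hydroxy-8-iodoflavan-4-ol F4, which is separated, and unreacted 7 is recovered.

**Step 6.**
- Risk: scrambling to the two symmetrical bis-ethers, or hydrolytic loss of the aryl–O–Si bond (the phenol is para to a carbonyl and a good leaving group) during isolation.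
- Fallback: it sets out from 4 and returns at 10. The silicon is attached in two separately controlled events through a hydrosilane.
  - Alcohol 4 with iPr2SiHCl and imidazole gives the isolable silyl ether (2R)-2-[(diisopropylsilyl)oxy]-2-methylbut-3-enyl acetate F5.
  - N-Bromosuccinimide (CH2Cl2, 0 °C) converts the Si–H bond of F5 into the bromosilane (2R)-2-{[bromo(diisopropyl)silyl]oxy}-2-methylbut-3-enyl acetate F6, which is not isolated.
  - Addition of phenol 8 and imidazole gives 10.

**Step 5.**
- Risk: slow coupling at the doubly ortho-oxygenated C8–I bond with competing protodeiodination, and partial epimerization of C2 on prolonged heating.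
- Fallback: it sets out from 6 and returns at 8. The C8–vinyl bond is made before C2 exists, so forcing conditions cannot touch a stereocenter.
  - Stille coupling of chromone 6 (Bu3SnCH=CH2, Pd(PPh3)4, DMF, 100 °C) gives 7-hydroxy-8-vinylchromone F7.
  - The asymmetric phenyl addition of step 4 is then run on F7 to give 8. The price is that the arylpalladium species must select the pyrone C2=C3 bond over the styrene.

## Further compounds

F1 | step 7 | butyl (2R)-1-acetoxy-2-methylbut-3-en-2-yl vinylboronate | CC(=O)OC[C@](C)(OB(C=C)OCCCC)C=C
F2 | step 7 | [(5R)-2-butoxy-5-methyl-2,5-dihydro-1,2-oxaborol-5-yl]methyl acetate | CC(=O)OC[C@@]1(C)C=CB(OCCCC)O1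
F3 | step 4 | rac-7-hydroxy-8-iodoflavanone | Oc1ccc2c(c1I)OC(c1ccccc1)CC2=O
F4 | step 4 | (2R,4R)-7-hydroxy-8-iodoflavan-4-ol (2,4-cis) | Oc1ccc2c(c1I)O[C@@H](c1ccccc1)C[C@H]2O
F5 | step 6 | (2R)-2-[(diisopropylsilyl)oxy]-2-methylbut-3-enyl acetate | CC(=O)OC[C@](C)(O[SiH](C(C)C)C(C)C)C=C
F6 | step 6 | (2R)-2-{[bromo(diisopropyl)silyl]oxy}-2-methylbut-3-enyl acetate | CC(=O)OC[C@](C)(O[Si](Br)(C(C)C)C(C)C)C=C
F7 | step 5 | 7-hydroxy-8-vinylchromone | C=Cc1c(O)ccc2c1occc2=O
A1 | alternative 1 | (2R)-2-hydroxy-2-methylbut-3-ynyl acetate | CC(=O)OC[C@](C)(O)C#C
A2 | alternative 1 | (2S)-7-hydroxy-8-[(3R)-4-acetoxy-3-hydroxy-3-methylbut-1-ynyl]flavanone | CC(=O)OC[C@](C)(O)C#Cc1c(O)ccc2c1O[C@H](c1ccccc1)CC2=O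
A3 | alternative 2 | (2S)-7-[(1-acetoxy-2-methylbut-3-yn-2-yl)oxy]flavanone (both epimers at the ether carbon) | CC(=O)OCC(C)(C#C)Oc1ccc2c(c1)O[C@H](c1ccccc1)CC2=O
A4 | alternative 2 | (2S)-2'-(acetoxymethyl)-2'-methyl-2'H-pyrano[2',3':7,8]flavanone (both epimers at C2') | CC(=O)OCC1(C)C=Cc2c(O1)ccc1c2O[C@H](c2ccccc2)CC1=O
A5 | alternative 2 | ortho-quinone methide from ring opening of A4 | CC(=O)OCC(C)=CC=C1C(=O)C=CC2=C1O[C@H](c1ccccc1)CC2=O
A6 | alternative 3 | (E)-1-{3-[(1Z,3R)-4-acetoxy-3-hydroxy-3-methylbut-1-enyl]-2,4-dihydroxyphenyl}-3-phenylprop-2-en-1-one | CC(=O)OC[C@](C)(O)/C=C\c1c(O)ccc(C(=O)/C=C/c2ccccc2)c1O
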